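The north-east run, with Z at 0.20 M and E at 0.30 M, suggests a better clock than hours: exposure, the mean of E times the elapsed time. On this clock each forward step, which takes up one E, is pseudo-first-order, provided the mean can stand in for the curve of E; the way back from X takes up no E and does not run on this clock.

| setting | north-east | flask |
|---|---|---|
| Z | 0.20 M | 0.20 M |
| E | 0.30 M | 0.600 M |
| remark | run made earlier |  |
| time |  | 6.0 d |

north-east run (percent of the Z charged)

| time / h | Z / % | D / % |
|---|---|---|
| 1.50 | 94.5 | 6.7 |
| 4.00 | 85.8 | 15.2 |
| 8.00 | 74.2 | 26.3 |
| 12.0 | 64.8 | 34.6 |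
| 20.0 | 51.1 | 47.3 |
| 25.0 | 44.3 | 53.8 |
| 30.0 | 40.6 | 58.4 |

(standard deviation of a reading: 0.5 percentage points)

- the Z standing at 6.0 d, as a percentage of the Z charged
- the D standing at 6.0 d, as a percentage of the Z charged
- the L standing at 6.0 d, as a percentage of the Z charged
- the X standing at 6.0 d, as a percentage of the Z charged

- the numbers in the tables scatter by 0.5 percentage points (one standard deviation)
- candidate steps: Z + E -> D; E + D -> L; E + L <-> X

In the north-east run at 25.0 h, Z reads 44.3%. Taking one E per Z lost, mean E is 0.244 M and the exposure 6.11 M·h. That gives a first constant of 0.133 /M/h, so a Z waits on average 7.50 M·h of exposure before becoming D.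

Over the last 3 readings of that run, centred near 25.0 h, Z plus D falls short of the charge by 1.50%. With D averaging 26.9% up to there, the second constant is 0.00913 /M/h.

In the new flask I first take E at 0.400 M, charge less Z, and let the early surplus pass. The exposure over 6.0 d is then 57.6 M·h, and D loses 36.7%.

The weak link is that mean, since each D lost takes at least one more E. Spread evenly over the run, this lowers mean E by 0.0367 M, so the exposure becomes 52.3 M·h. D's exposure, the flask's exposure less the wait, is 44.8 M·h.

I commit to Z at 0.0936%, D at 66.4%, and L and X together at 33.6%. The readings have no column for L or X, so I give no split.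

The forecast says Z 0.04%, D 68%, L 30% and X 2%, and of the third step, “I assume it is slower”.

The flask gives Z 0.0520%, D 70.3%, L 17.1% and X 12.6%.

    Z + E → D (k = 0.00232 /M/min)
    E + D → L (k = 1.25 × 10⁻⁴ /M/min)
    E + L ⇌ X (K = 2.50 /M, k = 0.00317 /M/min)

L's forward half-life toward X, with the other concentrations as charged, is 0.25 d, short against the 6.0 d. Read back through D's exposure of 44.8 M·h, the flask's D gives a second constant of 0.00787 /M/h, lower than my 0.00913 /M/h.

For the neighbour flask with E at 1.0 M, the same two passes with that constant give D's exposure as 99.5 M·h, and so D at 45.7%. The computed value is 48.5%.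

The readings come from a simulation from invented constants, noise included.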